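Everything rests on cutting both C–O bonds of the 1,2-dioxolane ring (O1, O2, C3, C4, C5). C3 and C5 are fully substituted peroxide carbons, 1,3-related across C4, so the O1–O2 bond can come intact from H2O2. In one operation H2O2 opens a trisubstituted epoxide at tertiary C5 and the new hydroperoxide opens a 2,2-disubstituted oxetane at tertiary C3 (5-exo), each with inversion. This closes the ring and sets both stereocentres (methyls cis). The precursor is the TBDPS ether of a (2R,3R)-epoxy alcohol linked through the C4 methylene to an (R)-2-methyloxetane. The released oxygens become the C5 aldehyde handle and the acetic acid arm.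

Key step: step 7

**Remarks on the chemistry**
- Assumption: enantiopure (R)-(−)-mevalonolactone, 8-bromooctan-1-ol and (2E,4E)-hepta-2,4-dienal are purchasable. Ring atoms are numbered O1, O2, C3 (acetic acid arm), C4, C5 (C16 chain) throughout.
- Stereochemical bookkeeping: the target is (3R,5R) with the two methyl groups cis.
  - Inversion at C5 requires the (2R,3R)-epoxide, hence D-(−)-tartrate on the E-allylic alcohol.
  - Inversion at C3 requires the (R)-oxetane, hence (R)-mevalonolactone, whose tertiary C–O bond stays intact until step 7.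
  - All other descriptor changes are CIP priority effects.
- Design of the precursor: the primary hydroxyl is carried as its TBDPS ether.
  - This removes one competing nucleophile (6-exo attack on the oxetane) and the Payne pathway.
  - It crowds the secondary carbinol released at the epoxide.
  - It keeps PhI(OAc)2 away from a free 1,2-diol in step 8.
  - It allows the hydroxyethyl arm to be oxidised selectively.
- Design of the front end:
  - The oxetane is closed on a carbonyl-free intermediate, because an oxetane β to a carbonyl group is prone to E1cB ring opening.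
  - The E-alkene is set by syn-carbometalation, because ketone olefination is poorly E-selective.
- Anhydrous ethereal H2O2 and all peroxides are handled on small scale behind a shield.
- Abbreviations: TBDPS = tert-butyldiphenylsilyl, TES = triethylsilyl, PT = 1-phenyl-1H-tetrazol-5-yl.

## Route

Step 1
Reactants: 1 (R)-mevalonolactone [(4R)-4-hydroxy-4-methyloxan-2-one]
Product: 3 (3S)-3-methylhex-5-yne-1,3-diol, via the lactol (4R)-4-methyloxane-2,4-diol 2 (not isolated)
Conditions: DIBAL-H (2.2 equiv), CH2Cl2, −78 °C; then MeOH, K2CO3, dimethyl (1-diazo-2-oxopropyl)phosphonate, −78 °C → rt; Rochelle salt work-up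
Reagents that add atoms: dimethyl (1-diazo-2-oxopropyl)phosphonate, CC(=O)C(=[N+]=[N-])P(=O)(OC)OC
Why: Low-temperature DIBAL-H reduction should stop at the lactol, and Seyferth–Gilbert homologation with the Ohira–Bestmann reagent converts its open hydroxy-aldehyde form (kept at low concentration by the closed lactol, which limits retro-aldol loss) into the terminal alkyne in the same flask, which avoids isolating a water-soluble lactol, keeps the two arms of the carbinol different and leaves the tertiary stereocentre untouched.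

Step 2
Reactants: 3 (3S)-3-methylhex-5-yne-1,3-diol
Product: 5 (3S,5E)-6-iodo-3,5-dimethylhex-5-ene-1,3-diol, via the (E)-alkenyldimethylalane dialkoxide 4 (not isolated)
Conditions: AlMe3 (4.5 equiv), Cp2ZrCl2 (0.25 equiv), CH2Cl2, 0 °C → rt; then I2, THF, −30 → 0 °C; aq. K2CO3
Reagents that add atoms: trimethylaluminium, C[Al](C)C; iodine, II
Why: Negishi zirconium-catalysed carboalumination adds methyl and aluminium syn across the terminal alkyne with methyl on the internal carbon (free homopropargylic hydroxyls are tolerated as dimethylaluminium alkoxides), and iodinolysis with retention fixes the E-trisubstituted geometry.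

Step 3
Reactants: 5 (3S,5E)-6-iodo-3,5-dimethylhex-5-ene-1,3-diol
Product: 6 (3S,5E)-3-hydroxy-6-iodo-3,5-dimethylhex-5-en-1-yl 4-methylbenzenesulfonate
Conditions: TsCl (1.1 equiv), Et3N, DMAP (5 mol %), CH2Cl2, 0 °C
Reagents that add atoms: 4-toluenesulfonyl chloride, Cc1ccc(cc1)S(=O)(=O)Cl
Why: Selective sulfonylation should occur at the primary hydroxyl because the tertiary carbinol is too hindered to react under these conditions.

Step 4
Reactants: 6 (3S,5E)-3-hydroxy-6-iodo-3,5-dimethylhex-5-en-1-yl 4-methylbenzenesulfonate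
Product: 7 (2S)-2-[(2E)-3-iodo-2-methylprop-2-en-1-yl]-2-methyloxetane
Conditions: KOtBu (1.2 equiv), THF, 0 °C → rt
Reagents that add atoms: none
Why: Intramolecular Williamson etherification (4-exo-tet) of the 1,3-diol monotosylate closes the oxetane without breaking the C–O bond at the stereocentre, and the absence of any carbonyl group excludes retro-aldol and β-elimination.

Step 5
Reactants: 7 (2S)-2-[(2E)-3-iodo-2-methylprop-2-en-1-yl]-2-methyloxetane
Product: 9 (2E)-3-methyl-4-[(2S)-2-methyloxetan-2-yl]but-2-en-1-ol, via the corresponding (E)-alkenyllithium 8 (not isolated)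
Conditions: t-BuLi (2.1 equiv), Et2O, −78 °C; then (CH2O)n, −78 °C → rt; H2O
Reagents that add atoms: formaldehyde (as paraformaldehyde), C=O
Why: Iodine–lithium exchange proceeds with retention of alkene geometry and the alkenyllithium is hydroxymethylated by formaldehyde, while an oxetane is inert to organolithiums at low temperature without a Lewis acid.

Step 6
Reactants: 9 (2E)-3-methyl-4-[(2S)-2-methyloxetan-2-yl]but-2-en-1-ol
Product: 11 tert-butyl({(2R,3R)-3-methyl-3-{[(2R)-2-methyloxetan-2-yl]methyl}oxiran-2-yl}methoxy)diphenylsilane, via [(2R,3R)-3-methyl-3-{[(2R)-2-methyloxetan-2-yl]methyl}oxiran-2-yl]methanol 10 (not isolated)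
Conditions: Ti(OiPr)4 (10 mol %), D-(−)-DIPT (12 mol %), TBHP (2 equiv, decane), 4 Å MS, CH2Cl2, −20 °C; P(OMe)3, −20 °C; then Et3N, DMAP (10 mol %), TBDPSCl (1.3 equiv), −20 °C → rt
Reagents that add atoms: tert-butyl hydroperoxide, CC(C)(C)OO; tert-butyl(chloro)diphenylsilane, CC(C)(C)[Si](Cl)(c1ccccc1)c1ccccc1
Why: Katsuki–Sharpless asymmetric epoxidation with the D-(−)-tartrate delivers oxygen to the face of the E-allylic alcohol that gives the (2R,3R)-epoxide under reagent control (the remote oxetane centre only makes the minor product a separable diastereomer), and in situ silylation after reduction of excess TBHP avoids aqueous isolation of the small polar epoxy alcohol.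

Step 7
Reactants: 11 tert-butyl({(2R,3R)-3-methyl-3-{[(2R)-2-methyloxetan-2-yl]methyl}oxiran-2-yl}methoxy)diphenylsilane; 12 hydrogen peroxide
Product: 14 (1R)-2-[(tert-butyldiphenylsilyl)oxy]-1-[(3S,5S)-3-(2-hydroxyethyl)-3,5-dimethyl-1,2-dioxolan-5-yl]ethan-1-ol, via (2R,3S)-1-[(tert-butyldiphenylsilyl)oxy]-3-hydroperoxy-3-methyl-4-[(2R)-2-methyloxetan-2-yl]butan-2-ol 13 (not isolated)
Conditions: H2O2 (anhydrous, ca. 10 equiv, MgSO4-dried Et2O solution), H3PMo12O40 (5 mol %), Et2O, 0 °C → rt
Reagents that add atoms: hydrogen peroxide (12), OO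
Why: Phosphomolybdic acid activates the more strained epoxide first and H2O2 attacks its tertiary carbon C5 anti to the C–O bond (borderline SN2, with positive charge stabilised at the tertiary carbon and disfavoured next to the silyloxymethyl group) to give hydroperoxide 13, the closest known reaction being the molybdenum-catalysed perhydrolysis of tertiary epoxides. The C5–OOH group then opens the acid-activated oxetane at tertiary C3 in a 5-exo-tet closure, the known hydroperoxide–oxetane cyclisation, which forms O2–C3, closes the only new ring (the 1,2-dioxolane) and releases the hydroxyethyl arm. C5 is controlled by the Sharpless-derived epoxide centre and C3 by the mevalonolactone-derived oxetane centre, each transcribed by inversion, so the methyl groups should end up cis [(3S,5S) in 14, the same spatial array as (3R,5R) in the target]. The step needs attack at the tertiary ring carbons, inversion rather than ionisation, and a hydroperoxide that outruns the hydroxyl groups. These are secured by the tertiary bias of both rings, by a large excess of anhydrous H2O2 in a poorly ionising ether at low temperature, by the alpha effect and small size of the terminal OOH oxygen, and by the TBDPS ether, which removes the primary hydroxyl and crowds the liberated secondary carbinol. Should the oxetane be perhydrolysed first, the C3–OOH closes 5-exo on the epoxide at C5 and the same ring results.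

Step 8
Reactants: 14 (1R)-2-[(tert-butyldiphenylsilyl)oxy]-1-[(3S,5S)-3-(2-hydroxyethyl)-3,5-dimethyl-1,2-dioxolan-5-yl]ethan-1-ol
Product: 16 2-[(3R,5S)-5-{(1R)-2-[(tert-butyldiphenylsilyl)oxy]-1-hydroxyethyl}-3,5-dimethyl-1,2-dioxolan-3-yl]acetic acid, via the corresponding (1,2-dioxolan-3-yl)acetaldehyde 15 (not isolated)
Conditions: TEMPO (20 mol %), PhI(OAc)2 (2.5 equiv), MeCN/H2O 1:1, rt
Reagents that add atoms: water, O
Why: Oxoammonium (TEMPO/PhI(OAc)2) oxidation takes the unhindered primary alcohol through the aldehyde hydrate to the acid under slightly acidic conditions, leaves the crowded secondary carbinol and the ditertiary peroxide alone, and cannot cleave a glycol because the primary oxygen is still silylated.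

Step 9
Reactants: 16 2-[(3R,5S)-5-{(1R)-2-[(tert-butyldiphenylsilyl)oxy]-1-hydroxyethyl}-3,5-dimethyl-1,2-dioxolan-3-yl]acetic acid
Product: 18 2-[(3R,5S)-5-formyl-3,5-dimethyl-1,2-dioxolan-3-yl]acetic acid, via 2-[(3R,5S)-5-[(1R)-1,2-dihydroxyethyl]-3,5-dimethyl-1,2-dioxolan-3-yl]acetic acid 17 (not isolated)
Conditions: TBAF/AcOH (1:1, 3 equiv), THF, 0 °C → rt; then H2O, NaIO4 (2 equiv), 0 °C → rt; pH 3, EtOAc
Reagents that add atoms: none
Why: Buffered fluoride desilylation avoids a free alkoxide next to the peroxide (which could fragment across C–C and O–O), and Malaprade periodate cleavage of the unveiled 1,2-diol excises one carbon to leave the non-enolisable C5 aldehyde without touching C5 or C3.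

Step 10
Reactants: 19 8-bromooctan-1-ol
Product: 20 (8-hydroxyoctyl)triphenylphosphonium bromide
Conditions: PPh3 (1.0 equiv), MeCN, reflux; recrystallised free of PPh3
Reagents that add atoms: triphenylphosphine, c1ccc(cc1)P(c1ccccc1)c1ccccc1
Why: SN2 quaternisation of triphenylphosphine by the primary bromide gives the crystalline salt, and removal of residual phosphine protects the peroxide in the next step.

Step 11
Reactants: 18 2-[(3R,5S)-5-formyl-3,5-dimethyl-1,2-dioxolan-3-yl]acetic acid; 20 (8-hydroxyoctyl)triphenylphosphonium bromide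
Product: 22 2-{(3R,5S)-5-[(1Z)-9-hydroxynon-1-en-1-yl]-3,5-dimethyl-1,2-dioxolan-3-yl}acetic acid, via sodium 8-(triphenyl-λ5-phosphanylidene)octan-1-olate 21 (not isolated)
Conditions: 20 (3 equiv), NaHMDS (5.8 equiv), THF, 0 °C; then 18, −78 → 0 °C; aq. citric acid
Reagents that add atoms: none
Why: Wittig olefination with the non-stabilised oxido-ylide is fast at low temperature on the non-enolisable aldehyde; one equivalent of ylide takes up the acid proton so the arm travels as an unreactive carboxylate, the ditertiary peroxide offers no α-hydrogen for Kornblum–DeLaMare cleavage, and the alkene geometry is irrelevant.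

Step 12
Reactants: 22 2-{(3R,5S)-5-[(1Z)-9-hydroxynon-1-en-1-yl]-3,5-dimethyl-1,2-dioxolan-3-yl}acetic acid
Product: 23 2-[(3R,5R)-5-(9-hydroxynonyl)-3,5-dimethyl-1,2-dioxolan-3-yl]acetic acid
Conditions: KO2C–N=N–CO2K (excess), AcOH (slow addition), MeOH, 0 °C → rt
Reagents that add atoms: none
Why: Diimide reduction transfers H2 to the C=C bond in a concerted syn process and leaves the O–O bond intact, unlike catalytic hydrogenation.

Step 13
Reactants: 23 2-[(3R,5R)-5-(9-hydroxynonyl)-3,5-dimethyl-1,2-dioxolan-3-yl]acetic acid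
Product: 24 2-[(3R,5R)-3,5-dimethyl-5-(9-oxononyl)-1,2-dioxolan-3-yl]acetic acid
Conditions: Dess–Martin periodinane (1.3 equiv), CH2Cl2, 0 °C → rt
Reagents that add atoms: none
Why: Dess–Martin oxidation stops at the aldehyde under neutral to slightly acidic conditions that the free acid and the peroxide tolerate.

Step 14
Reactants: 25 (2E,4E)-hepta-2,4-dienal
Product: 26 (2E,4E)-hepta-2,4-dien-1-ol
Conditions: NaBH4, MeOH, 0 °C
Reagents that add atoms: none
Why: Borohydride 1,2-reduction of the dienal gives the dienol with both double bonds unchanged.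

Step 15
Reactants: 26 (2E,4E)-hepta-2,4-dien-1-ol
Product: 27 (2E,4E)-1-bromohepta-2,4-diene
Conditions: PBr3 (0.4 equiv), Et2O, −10 → 0 °C; used at once
Reagents that add atoms: phosphorus tribromide, BrP(Br)Br
Why: Bromination of the primary dienylic alcohol through its phosphite ester proceeds at low temperature at the terminal carbon and keeps the conjugated E,E-diene.

Step 16
Reactants: 27 (2E,4E)-1-bromohepta-2,4-diene
Product: 28 diethyl [(2E,4E)-hepta-2,4-dien-1-yl]phosphonate
Conditions: P(OEt)3 (neat), 100 °C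
Reagents that add atoms: triethyl phosphite, CCOP(OCC)OCC
Why: The Michaelis–Arbuzov reaction of the reactive dienylic bromide gives the phosphonate with loss of ethyl bromide.

Step 17
Reactants: 24 2-[(3R,5R)-3,5-dimethyl-5-(9-oxononyl)-1,2-dioxolan-3-yl]acetic acid; 28 diethyl [(2E,4E)-hepta-2,4-dien-1-yl]phosphonate
Product: 30 2-{(3R,5R)-5-[(9E,11E,13E)-hexadeca-9,11,13-trien-1-yl]-3,5-dimethyl-1,2-dioxolan-3-yl}acetic acid (target), via the lithiated phosphonate 29 (not isolated)
Conditions: 28 (3 equiv), LiHMDS (2.8 equiv), THF/DMPU, −78 °C; then 24, −78 → 0 °C; pH 4 buffer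
Reagents that add atoms: none
Why: Horner–Wadsworth–Emmons olefination with the dienylphosphonate anion is E-selective at the new double bond; base is kept below the phosphonate so no free amide remains, the acid is protected as its lithium carboxylate against β-elimination of the peroxide, and the sensitive triene appears only in the last step, after all oxidations.

## Compound list

1 | (R)-mevalonolactone | C[C@@]1(O)CCOC(=O)C1 | starting material
2 | (4R)-4-methyloxane-2,4-diol (lactol) | C[C@@]1(O)CCOC(O)C1 | intermediate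
3 | (3S)-3-methylhex-5-yne-1,3-diol | C[C@@](CC#C)(O)CCO | intermediate
4 | (E)-alkenyldimethylalane dialkoxide: dimethyl[(1E,4S)-4,6-bis(dimethylalumanyloxy)-2,4-dimethylhex-1-en-1-yl]alumane | C[C@@](C/C(C)=C/[Al](C)C)(O[Al](C)C)CCO[Al](C)C | intermediate
5 | (3S,5E)-6-iodo-3,5-dimethylhex-5-ene-1,3-diol | C[C@@](C/C(C)=C/I)(O)CCO | intermediate
6 | (3S,5E)-3-hydroxy-6-iodo-3,5-dimethylhex-5-en-1-yl 4-methylbenzenesulfonate | C[C@@](C/C(C)=C/I)(O)CCOS(=O)(=O)c1ccc(C)cc1 | intermediate
7 | (2S)-2-[(2E)-3-iodo-2-methylprop-2-en-1-yl]-2-methyloxetane | C[C@@]1(C/C(C)=C/I)OCC1 | intermediate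
8 | (E)-alkenyllithium from 7 | C[C@@]1(C/C(C)=C/[Li])OCC1 | intermediate
9 | (2E)-3-methyl-4-[(2S)-2-methyloxetan-2-yl]but-2-en-1-ol | C[C@@]1(C/C(C)=C/CO)OCC1 | intermediate
10 | [(2R,3R)-3-methyl-3-{[(2R)-2-methyloxetan-2-yl]methyl}oxiran-2-yl]methanol | OC[C@H]1O[C@]1(C)C[C@@]2(C)CCO2 | intermediate
11 | tert-butyl({(2R,3R)-3-methyl-3-{[(2R)-2-methyloxetan-2-yl]methyl}oxiran-2-yl}methoxy)diphenylsilane (TBDPS ether of 10) | CC(C)(C)[Si](c1ccccc1)(c1ccccc1)OC[C@H]1O[C@]1(C)C[C@@]2(C)CCO2 | intermediate
12 | hydrogen peroxide | OO | starting material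
13 | (2R,3S)-1-[(tert-butyldiphenylsilyl)oxy]-3-hydroperoxy-3-methyl-4-[(2R)-2-methyloxetan-2-yl]butan-2-ol | CC(C)(C)[Si](c1ccccc1)(c1ccccc1)OC[C@@H](O)[C@@](C)(OO)C[C@@]2(C)CCO2 | intermediate
14 | (1R)-2-[(tert-butyldiphenylsilyl)oxy]-1-[(3S,5S)-3-(2-hydroxyethyl)-3,5-dimethyl-1,2-dioxolan-5-yl]ethan-1-ol | CC(C)(C)[Si](c1ccccc1)(c1ccccc1)OC[C@@H](O)[C@]2(C)C[C@](C)(CCO)OO2 | intermediate
15 | 2-[(3R,5S)-5-{(1R)-2-[(tert-butyldiphenylsilyl)oxy]-1-hydroxyethyl}-3,5-dimethyl-1,2-dioxolan-3-yl]acetaldehyde | CC(C)(C)[Si](c1ccccc1)(c1ccccc1)OC[C@@H](O)[C@]2(C)C[C@](C)(CC=O)OO2 | intermediate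
16 | 2-[(3R,5S)-5-{(1R)-2-[(tert-butyldiphenylsilyl)oxy]-1-hydroxyethyl}-3,5-dimethyl-1,2-dioxolan-3-yl]acetic acid | CC(C)(C)[Si](c1ccccc1)(c1ccccc1)OC[C@@H](O)[C@]2(C)C[C@](C)(CC(=O)O)OO2 | intermediate
17 | 2-[(3R,5S)-5-[(1R)-1,2-dihydroxyethyl]-3,5-dimethyl-1,2-dioxolan-3-yl]acetic acid | OC[C@@H](O)[C@]1(C)C[C@](C)(CC(=O)O)OO1 | intermediate
18 | 2-[(3R,5S)-5-formyl-3,5-dimethyl-1,2-dioxolan-3-yl]acetic acid | O=C[C@]1(C)C[C@](C)(CC(=O)O)OO1 | intermediate
19 | 8-bromooctan-1-ol | OCCCCCCCCBr | starting material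
20 | (8-hydroxyoctyl)triphenylphosphonium bromide | [Br-].OCCCCCCCC[P+](c1ccccc1)(c1ccccc1)c1ccccc1 | intermediate
21 | sodium 8-(triphenyl-λ5-phosphanylidene)octan-1-olate | [Na+].[O-]CCCCCCCC=P(c1ccccc1)(c1ccccc1)c1ccccc1 | intermediate
22 | 2-{(3R,5S)-5-[(1Z)-9-hydroxynon-1-en-1-yl]-3,5-dimethyl-1,2-dioxolan-3-yl}acetic acid | OCCCCCCC/C=C\[C@]1(C)C[C@](C)(CC(=O)O)OO1 | intermediate
23 | 2-[(3R,5R)-5-(9-hydroxynonyl)-3,5-dimethyl-1,2-dioxolan-3-yl]acetic acid | OCCCCCCCCC[C@]1(C)C[C@](C)(CC(=O)O)OO1 | intermediate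
24 | 2-[(3R,5R)-3,5-dimethyl-5-(9-oxononyl)-1,2-dioxolan-3-yl]acetic acid | O=CCCCCCCCC[C@]1(C)C[C@](C)(CC(=O)O)OO1 | intermediate
25 | (2E,4E)-hepta-2,4-dienal | CC/C=C/C=C/C=O | starting material
26 | (2E,4E)-hepta-2,4-dien-1-ol | CC/C=C/C=C/CO | intermediate
27 | (2E,4E)-1-bromohepta-2,4-diene | CC/C=C/C=C/CBr | intermediate
28 | diethyl [(2E,4E)-hepta-2,4-dien-1-yl]phosphonate | CC/C=C/C=C/CP(=O)(OCC)OCC | intermediate
29 | lithiated phosphonate from 28 | [Li+].CC/C=C/C=C/[CH-]P(=O)(OCC)OCC | intermediate
30 | 2-{(3R,5R)-5-[(9E,11E,13E)-hexadeca-9,11,13-trien-1-yl]-3,5-dimethyl-1,2-dioxolan-3-yl}acetic acid | CC/C=C/C=C/C=C/CCCCCCCC[C@]1(C)C[C@](C)(CC(=O)O)OO1 | target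

Total step count: 17. Longest linear sequence: 13 steps (steps 1–9, 11–13 and 17, from (R)-mevalonolactone).

## Steps most likely to fail

**1. Step 7.** The secondary hydroxyl liberated on epoxide opening may compete with the hydroperoxide in the 5-exo opening of the oxetane. Partial ionisation at the tertiary carbons may also erode the inversion.

The fallback makes the two C–O bonds in separate operations with the rival carbinol masked. It sets out from 11 and comes back at 14. Perhydrolysis of 11 with a low catalyst loading at 0 °C is stopped at hydroperoxide 13, which is isolated. TESCl, imidazole and DMAP cap both the OOH and the secondary OH to give the bis(triethylsilyl) derivative F1. K2CO3 in MeOH at 0 °C cleaves only the far more labile peroxysilane to give the mono-TES hydroperoxide F2. A catalytic acid (camphorsulfonic acid or TMSOTf, CH2Cl2, low temperature) then effects the hydroperoxide–oxetane closure, with no free hydroxyl present until the ring is formed. This gives the O-TES dioxolane F3. PPTS in MeOH removes the TES group and the route is rejoined at 14.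

**2. Step 11.** Addition to the neopentyl-type α-peroxy aldehyde may be slow. Alkoxide adducts formed under the strongly basic conditions may fragment across the C5–CHO and O–O bonds.

The fallback exposes the hindered aldehyde only to a neutral stabilised ylide and builds the chain in two stages. It sets out from 18 and comes back at 23. (Triphenylphosphoranylidene)acetaldehyde (2.2 equiv, toluene, rt to 40 °C, no base) converts 18 into the (E)-enal acid F4. Separately, 6-bromohexan-1-ol and PPh3 give (6-hydroxyhexyl)triphenylphosphonium bromide F5. This salt is deprotonated with NaHMDS and combined at −78 °C with the remote, unhindered enal carbonyl to give the (1E,3Z)-dienol acid F6. Excess diimide saturates both double bonds and the route is rejoined at 23.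

**3. Step 17.** E-selectivity at the new double bond may be incomplete, and material may be lost in separating geometric isomers of a polar, sensitive triene acid.

The fallback reverses the polarity to a Julia–Kocienski olefination that uses 25 directly as the electrophile. It sets out from 18 and 25 and comes back at 30. Excess 1,8-dibromooctane with 1-phenyl-1H-tetrazole-5-thiol and K2CO3 gives the bromo sulfide F7, and PPh3 in MeCN converts it into the phosphonium salt F8. Wittig reaction of its ylide (NaHMDS) with 18 gives the (Z)-alkenyl sulfide F9, and diimide gives the saturated sulfide F10. (NH4)6Mo7O24/H2O2 in EtOH gives the PT sulfone F11. KHMDS (2.1 equiv, DME, −60 °C) followed by 25 closes the triene and the route comes back at 30.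

## Further compounds

F1 | step 7 | (2R,3S)-1-(TBDPS-oxy)-3-methyl-4-[(2R)-2-methyloxetan-2-yl]-2-(triethylsilyloxy)-3-(triethylsilylperoxy)butane | CC(C)(C)[Si](c1ccccc1)(c1ccccc1)OC[C@@H](O[Si](CC)(CC)CC)[C@@](C)(OO[Si](CC)(CC)CC)C[C@@]2(C)CCO2
F2 | step 7 | (2R,3S)-1-(TBDPS-oxy)-3-hydroperoxy-3-methyl-4-[(2R)-2-methyloxetan-2-yl]-2-(triethylsilyloxy)butane | CC(C)(C)[Si](c1ccccc1)(c1ccccc1)OC[C@@H](O[Si](CC)(CC)CC)[C@@](C)(OO)C[C@@]2(C)CCO2
F3 | step 7 | 2-[(3S,5S)-5-{(1R)-2-(TBDPS-oxy)-1-(triethylsilyloxy)ethyl}-3,5-dimethyl-1,2-dioxolan-3-yl]ethan-1-ol | CC(C)(C)[Si](c1ccccc1)(c1ccccc1)OC[C@@H](O[Si](CC)(CC)CC)[C@]2(C)C[C@](C)(CCO)OO2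
F4 | step 11 | 2-{(3R,5S)-3,5-dimethyl-5-[(1E)-3-oxoprop-1-en-1-yl]-1,2-dioxolan-3-yl}acetic acid | O=C/C=C/[C@]1(C)C[C@](C)(CC(=O)O)OO1
F5 | step 11 | (6-hydroxyhexyl)triphenylphosphonium bromide | [Br-].OCCCCCC[P+](c1ccccc1)(c1ccccc1)c1ccccc1
F6 | step 11 | 2-{(3R,5S)-5-[(1E,3Z)-9-hydroxynona-1,3-dien-1-yl]-3,5-dimethyl-1,2-dioxolan-3-yl}acetic acid | OCCCCC/C=C\C=C\[C@]1(C)C[C@](C)(CC(=O)O)OO1
F7 | step 17 | 5-[(8-bromooctyl)sulfanyl]-1-phenyl-1H-tetrazole | BrCCCCCCCCSc1nnnn1-c1ccccc1
F8 | step 17 | triphenyl{8-[(1-phenyl-1H-tetrazol-5-yl)sulfanyl]octyl}phosphonium bromide | [Br-].c1ccccc1-n1nnnc1SCCCCCCCC[P+](c1ccccc1)(c1ccccc1)c1ccccc1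
F9 | step 17 | 2-{(3R,5S)-3,5-dimethyl-5-{(1Z)-9-[(1-phenyl-1H-tetrazol-5-yl)sulfanyl]non-1-en-1-yl}-1,2-dioxolan-3-yl}acetic acid | c1ccccc1-n1nnnc1SCCCCCCC/C=C\[C@]2(C)C[C@](C)(CC(=O)O)OO2
F10 | step 17 | 2-{(3R,5R)-3,5-dimethyl-5-{9-[(1-phenyl-1H-tetrazol-5-yl)sulfanyl]nonyl}-1,2-dioxolan-3-yl}acetic acid | c1ccccc1-n1nnnc1SCCCCCCCCC[C@]2(C)C[C@](C)(CC(=O)O)OO2
F11 | step 17 | 2-{(3R,5R)-3,5-dimethyl-5-{9-[(1-phenyl-1H-tetrazol-5-yl)sulfonyl]nonyl}-1,2-dioxolan-3-yl}acetic acid | c1ccccc1-n1nnnc1S(=O)(=O)CCCCCCCCC[C@]2(C)C[C@](C)(CC(=O)O)OO2
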